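The runs come from a simulation for substances that don't exist; the scatter is artificial.

You have no constants for the proposed steps, so take from oak a ratio of them that splits substrate between target and side product.

| setting | oak | alder | east | west | north-west | south-west |
|---|---|---|---|---|---|---|
| substrate | 0.20 M | 0.20 M | 0.20 M | 0.20 M (fed, over 30 min) | 0.20 M (in portions, 4, over 30 min) | 0.20 M |
| reagent | 0.50 M | 0.25 M | 0.500 M | 0.500 M | 0.500 M | 0.500 M (fed, over 30 min) |
| remark | run made earlier | run made earlier | everything together at the start | all else is in the flask from the start; the feed brings no volume worth counting | first portion at the start, last at 30 min | all else is in the flask from the start; the feed brings no volume worth counting |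
| time |  |  | 2.5 h | 2.5 h | 2.5 h | 2.5 h |

oak run (percent of the substrate charged)

| time / h | target / % | side product / % |
|---|---|---|
| 0.500 | 0 | 0 |
| 1.00 | 2 | 2 |
| 1.50 | 16 | 19 |
| 2.00 | 35 | 46 |
| 2.50 | 43 | 54 |

alder run (percent of the substrate charged)

| time / min | target / % | side product / % |
|---|---|---|
| 2.50 | 0 | 0 |
| 5.00 | 1 | 0 |
| 8.00 | 0 | 0 |
| 15.0 | 0 | 1 |
| 30.0 | 1 | 2 |

(each reading ± 2 percentage points)

- in percentages every species weighs as the substrate in it: one side product counts as two
- the analysis behind the earlier runs scatters by 2 percentage points, standard deviation
- steps that have been proposed: substrate + reagent + released group -> target + 2 released group; substrate + reagent -> target + released group; substrate + target -> side product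

- the best flask by share of target in target plus side product; "all alike" if 1.5 percentage points covers them all (east / west / north-west / south-west / all alike)
- share of target in target plus side product at the end, east
- share of target in target plus side product at the end, west
- share of target in target plus side product at the end, north-west
- share of target in target plus side product at the end, south-west

The proposed steps are: substrate, reagent and released group give target and two released group; substrate and reagent give target and released group; substrate and target give side product. Substrate stands in each step, so it cancels when you divide the side-product rate by the target rate, while c(reagent) stays in the target steps and c(target) over c(released group) stays as well. I take the step with released group as the main target step, and oak's share of target is 45.7% at 1.50 h and 44.3% at 2.50 h, so I assume that last ratio steady and reckon with this rule: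

side product / target = a / c(reagent)

share of target = c(reagent) / (c(reagent) + a)

Each target and each side product took one reagent, and a side product counts two in the percentages. Oak's reagent at 2.50 h therefore gives:

reagent used = 0.140 M

mean c(reagent) = 0.430 M

a = 0.430 M × 54% / 43% = 0.540 M

This a is the break-even reagent level, the reagent concentration at which target and side product come out equal, a selectivity factor written as a concentration. East is oak's recipe, so the rule returns oak's own reading, 44.3%, with the scatter of that reading.

The first doubt is south-west: its reagent starts low, and a low c(reagent) means a poor share. But its feed ends at 30 min, earlier than oak's 1.00 h reading, where target is 2%.

The second doubt is that fed flasks start late. Taken as delayed by the whole feed, they compare with oak's 2.00 h reading, whose share is 43.2%, a gap of 1.1 percentage points between two readings that both carry scatter, set against the margin of 1.5 points. So my estimate is all alike, with east at 44.3% and the fed flasks about that gap below it.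

The forecast says all alike, with east at 44% and each fed flask at 44.5%, slightly above east where mine lies below. Of the delayed flasks it says: “Almost all reaction then happens with reagent near 0.5 M”.

The flasks give all alike: east 40.8%, west 41.1%, north-west 41.1%, south-west 41.1%.

    substrate + reagent + released group → target + 2 released group (k = 0.0130 /M²/s)
    substrate + reagent → target + released group (k = 7.90 × 10⁻⁷ /M/s)
    substrate + target → side product (k = 0.00390 /M/s)

At the end of its feed, south-west holds target 0.0489% and side product 0.0372%. North-west ends with 74.9% of its reagent, a level midway between start and end of 0.437 M, so a gives 44.7% against the flask's 41.1%. The neighbour is north-west with 0.80 M of substrate. It ends with 7.79% of its reagent, a midway level of 0.269 M, so a gives 33.3%, and the flask gives 15.6%.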